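A direct plan would form the C(beta)–aryl bond of the three-carbon linker last: the MOM-protected 5-prenylcatechol boronate A1 would be added to the aryl vinyl ketone A2 with [Rh(OH)(cod)]2 as catalyst, and five MOM groups would then be removed. Its weakest points would be:
- the direct C-prenylation of 2,4,6-trihydroxyacetophenone to A3, where the ambident phenolate would also give O-alkyl and bis-alkyl products;
- the three-operation, one-carbon extension of the acetyl group to the vinyl ketone A2 (Mannich reaction, quaternisation, elimination), which would add length without complexity and deliver a polymerisable enone;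
- the conjugate addition itself, in which a twisted, di-ortho-substituted enone would meet an electron-rich arylboronate prone to protodeboronation.

**Strategy.** The new route builds ring A last from an open chain, as the plant does: ring A's oxygens at C2', C4' and C6' are read as the carbonyls of a polyketide and C1' as the carbon between two of them. A Claisen (Dieckmann-type) cyclisation of a 4-prenyl-3,5,7-trioxononanoate that already carries ring B on a saturated two-carbon tether forms the C1'–C6' bond and, in one operation, the acylphloroglucinol with its prenyl group fixed between two hydroxyls by an earlier alkylation of an acyclic 1,3-diketone. Ring A thus needs no prenylation of a phenol, no protecting group, no vinyl ketone and no conjugate addition.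

Key step: step 8

Remark on the chemistry: methyl 3,5-dioxohexanoate and the tert-butyl carbonate of 2-methylbut-3-en-2-ol are taken as purchasable; the C4 centre of the prenylated diketo ester and of the triketo ester is racemic, enolisable and lost on aromatisation.

Step 1
Reactants: 1 3,4-dihydroxybenzaldehyde; 2 tert-butyl 2-methylbut-3-en-2-yl carbonate
Product: 3 3-hydroxy-4-[(2-methylbut-3-en-2-yl)oxy]benzaldehyde
Conditions: Pd(PPh3)4 (2 mol%), 2 (1.05 equiv), 4 Å MS, THF, 0 °C
Reagents that add atoms: tert-butyl 2-methylbut-3-en-2-yl carbonate 2, CC(C)(C)OC(=O)OC(C)(C)C=C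
Why: Tsuji–Trost O-allylation, in which zerovalent palladium ionises 2 to a 1,1-dimethyl-pi-allyl complex and tert-butoxide, the alkoxide deprotonates the far more acidic 4-OH (para to CHO), and the phenoxide attacks the more substituted allyl terminus to give the tertiary ether under kinetic control.

Step 2
Reactants: 3 3-hydroxy-4-[(2-methylbut-3-en-2-yl)oxy]benzaldehyde
Product: 4 3,4-dihydroxy-5-(3-methylbut-2-en-1-yl)benzaldehyde
Conditions: N,N-diethylaniline, 140 °C, Ar
Reagents that add atoms: none
Why: Aromatic Claisen rearrangement ([3,3]-sigmatropic shift, then enolisation), in which the terminal CH2 of the 1,1-dimethylallyl group bonds to C5, the only ortho carbon that bears hydrogen, so that a linear prenyl group should appear next to the 4-OH.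

Step 3
Reactants: 4 3,4-dihydroxy-5-(3-methylbut-2-en-1-yl)benzaldehyde
Product: 5 3,4-bis(methoxymethoxy)-5-(3-methylbut-2-en-1-yl)benzaldehyde
Conditions: MOMCl (3 equiv), i-Pr2NEt (4 equiv), CH2Cl2, 0 °C → rt
Reagents that add atoms: chloromethyl methyl ether (MOMCl), COCCl
Why: O-alkylation of both phenols by the reactive alpha-chloro ether (MOM protection) should give base-stable acetals for the enolate chemistry ahead.

Step 4
Reactants: 5 3,4-bis(methoxymethoxy)-5-(3-methylbut-2-en-1-yl)benzaldehyde; 6 diethyl {2-[methoxy(methyl)amino]-2-oxoethyl}phosphonate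
Product: 7 (2E)-3-[3,4-bis(methoxymethoxy)-5-(3-methylbut-2-en-1-yl)phenyl]-N-methoxy-N-methylprop-2-enamide
Conditions: 6 (1.2 equiv), NaH (1.2 equiv), THF, 0 °C → rt
Reagents that add atoms: diethyl {2-[methoxy(methyl)amino]-2-oxoethyl}phosphonate 6, CCOP(=O)(CC(=O)N(C)OC)OCC
Why: Horner–Wadsworth–Emmons olefination with the stabilised phosphonate anion should give the (E)-enamide and install the Weinreb amide in the same operation.

Step 5
Reactants: 7 (2E)-3-[3,4-bis(methoxymethoxy)-5-(3-methylbut-2-en-1-yl)phenyl]-N-methoxy-N-methylprop-2-enamide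
Product: 8 3-[3,4-bis(methoxymethoxy)-5-(3-methylbut-2-en-1-yl)phenyl]-N-methoxy-N-methylpropanamide
Conditions: H2 (3 atm), RhCl(PPh3)3 (5 mol%), benzene/EtOH (1:1), 40 °C
Reagents that add atoms: none
Why: Homogeneous hydrogenation with RhCl(PPh3)3 should reduce the disubstituted conjugated C=C, whereas trisubstituted olefins such as the prenyl group, the N–O bond and the acetals are inert to this catalyst.

Step 6
Reactants: 9 methyl 3,5-dioxohexanoate; 10 prenyl bromide (1-bromo-3-methylbut-2-ene)
Product: 12 methyl 4-(3-methylbut-2-en-1-yl)-3,5-dioxohexanoate, via sodium enolate 11 (not isolated)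
Conditions: 9 (1.5 equiv), NaH (1.0 equiv), THF, 0 °C; then 10 (1.0 equiv), 0 °C → rt
Reagents that add atoms: prenyl bromide 10, CC(C)=CCBr
Why: C-alkylation of a 1,3-diketone enolate by an allylic bromide at the most acidic carbon (C4, between the two ketones), with excess 9 suppressing bis-alkylation; a minor C2-alkylated isomer would converge on the same ring A in step 8, because the two ring carbons flanking C1' are equivalent.

Step 7
Reactants: 12 methyl 4-(3-methylbut-2-en-1-yl)-3,5-dioxohexanoate; 8 3-[3,4-bis(methoxymethoxy)-5-(3-methylbut-2-en-1-yl)phenyl]-N-methoxy-N-methylpropanamide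
Product: 14 methyl 9-[3,4-bis(methoxymethoxy)-5-(3-methylbut-2-en-1-yl)phenyl]-4-(3-methylbut-2-en-1-yl)-3,5,7-trioxononanoate, via trilithium trienolate 13 (not isolated)
Conditions: 12 (2.0 equiv), LiN(i-Pr)2 (6.2 equiv), THF, −78 → 0 °C; then 8 (1.0 equiv), −78 → 0 °C; AcOH quench at −78 °C; crude 14 used at once
Reagents that add atoms: none
Why: Claisen-type acylation of a 1,3,5-tricarbonyl polyanion at its last-formed and most nucleophilic terminal carbon (C6), the Weinreb amide giving a chelated tetrahedral adduct that releases the ketone only on quench, so that neither over-addition nor proton transfer from the product should interfere.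

Step 8
Reactants: 14 methyl 9-[3,4-bis(methoxymethoxy)-5-(3-methylbut-2-en-1-yl)phenyl]-4-(3-methylbut-2-en-1-yl)-3,5,7-trioxononanoate
Product: 16 3-[3,4-bis(methoxymethoxy)-5-(3-methylbut-2-en-1-yl)phenyl]-1-[2,4,6-trihydroxy-3-(3-methylbut-2-en-1-yl)phenyl]propan-1-one, via 2-acylcyclohexane-1,3,5-trione 15 (not isolated)
Conditions: Mg(OMe)2 (5 equiv), MeOH, rt → 60 °C, Ar; then cold aq. AcOH
Reagents that add atoms: none
Why: Mg(OMe)2 should convert 14 into a magnesium polyenolate in which the C3, C5 and C7 ketones are tied up as chelated 1,3-dicarbonyl enolates, so that the ester C1 is the only electrophilic carbonyl left; C6, the nucleophilic carbon of the C5–C7 diketonate, attacks C1, methoxide is expelled, and the 2-acylcyclohexane-1,3,5-trione 15 enolises irreversibly to the phloroglucinol. The closest known reaction type is the biomimetic Claisen cyclisation of 3,5,7-triketo esters and of tetraacetic lactone to acylphloroglucinols with Mg(OMe)2, the laboratory counterpart of the chalcone synthase ring closure. Ring A is closed in the 6-exo-trig mode, a Dieckmann-type attack of an enolate carbon on the ester carbonyl that forms the C1'–C6' bond, and no other ring is formed. No stereocentre is created, and the racemic C4 centre of 14 disappears on aromatisation. The step needs Claisen closure (C6 to C1) to win over aldol closure (C2 to the C7 ketone), which would give a resorcylate; this is secured by keeping C1 as a methyl ester and by magnesium chelation in anhydrous methanol, which deactivates the ketones as electrophiles, while any 4-hydroxy-2-pyranone formed by O-acylation is reopened by methoxide and funnelled to the same product. The prenyl position needs no control here, since C4 of the chain becomes the ring carbon between two hydroxyls, and the MOM acetals and both prenyl olefins are inert to the basic medium.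

Step 9
Reactants: 16 3-[3,4-bis(methoxymethoxy)-5-(3-methylbut-2-en-1-yl)phenyl]-1-[2,4,6-trihydroxy-3-(3-methylbut-2-en-1-yl)phenyl]propan-1-one
Product: 17 3-[3,4-dihydroxy-5-(3-methylbut-2-en-1-yl)phenyl]-1-[2,4,6-trihydroxy-3-(3-methylbut-2-en-1-yl)phenyl]propan-1-one (the target)
Conditions: 3 M aq. HCl, MeOH, rt → 40 °C, Ar; NaHCO3 quench at full conversion
Reagents that add atoms: none
Why: Acid-catalysed acetal methanolysis of the two MOM ethers via oxocarbenium ions should be much faster than protonation of the trisubstituted olefins in dilute methanolic HCl, so that the ortho-prenyl phenols are released without chroman formation.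

**Compound list**

1 | 3,4-dihydroxybenzaldehyde | O=Cc1ccc(O)c(O)c1 | starting material
2 | tert-butyl 2-methylbut-3-en-2-yl carbonate | CC(C)(C)OC(=O)OC(C)(C)C=C | starting material
3 | 3-hydroxy-4-[(2-methylbut-3-en-2-yl)oxy]benzaldehyde | O=Cc1ccc(OC(C)(C)C=C)c(O)c1 | intermediate
4 | 3,4-dihydroxy-5-(3-methylbut-2-en-1-yl)benzaldehyde | O=Cc1cc(O)c(O)c(CC=C(C)C)c1 | intermediate
5 | 3,4-bis(methoxymethoxy)-5-(3-methylbut-2-en-1-yl)benzaldehyde | O=Cc1cc(OCOC)c(OCOC)c(CC=C(C)C)c1 | intermediate
6 | diethyl {2-[methoxy(methyl)amino]-2-oxoethyl}phosphonate | CCOP(=O)(CC(=O)N(C)OC)OCC | starting material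
7 | (2E)-3-[3,4-bis(methoxymethoxy)-5-(3-methylbut-2-en-1-yl)phenyl]-N-methoxy-N-methylprop-2-enamide | CON(C)C(=O)/C=C/c1cc(OCOC)c(OCOC)c(CC=C(C)C)c1 | intermediate
8 | 3-[3,4-bis(methoxymethoxy)-5-(3-methylbut-2-en-1-yl)phenyl]-N-methoxy-N-methylpropanamide | CON(C)C(=O)CCc1cc(OCOC)c(OCOC)c(CC=C(C)C)c1 | intermediate
9 | methyl 3,5-dioxohexanoate | COC(=O)CC(=O)CC(C)=O | starting material
10 | prenyl bromide (1-bromo-3-methylbut-2-ene) | CC(C)=CCBr | starting material
11 | sodium enolate of 9 (C4 diketonate) | COC(=O)CC(=O)C=C(C)O[Na] | intermediate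
12 | methyl 4-(3-methylbut-2-en-1-yl)-3,5-dioxohexanoate (racemic) | COC(=O)CC(=O)C(CC=C(C)C)C(C)=O | intermediate
13 | trilithium trienolate of 12 | C=C(O[Li])C(CC=C(C)C)=C(O[Li])C=C(O[Li])OC | intermediate
14 | methyl 9-[3,4-bis(methoxymethoxy)-5-(3-methylbut-2-en-1-yl)phenyl]-4-(3-methylbut-2-en-1-yl)-3,5,7-trioxononanoate (racemic) | COC(=O)CC(=O)C(CC=C(C)C)C(=O)CC(=O)CCc1cc(CC=C(C)C)c(OCOC)c(OCOC)c1 | intermediate
15 | 2-{3-[3,4-bis(methoxymethoxy)-5-(3-methylbut-2-en-1-yl)phenyl]propanoyl}-4-(3-methylbut-2-en-1-yl)cyclohexane-1,3,5-trione | O=C1CC(=O)C(CC=C(C)C)C(=O)C1C(=O)CCc1cc(CC=C(C)C)c(OCOC)c(OCOC)c1 | intermediate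
16 | 3-[3,4-bis(methoxymethoxy)-5-(3-methylbut-2-en-1-yl)phenyl]-1-[2,4,6-trihydroxy-3-(3-methylbut-2-en-1-yl)phenyl]propan-1-one | CC(C)=CCc1cc(CCC(=O)c2c(O)cc(O)c(CC=C(C)C)c2O)cc(OCOC)c1OCOC | intermediate
17 | 3-[3,4-dihydroxy-5-(3-methylbut-2-en-1-yl)phenyl]-1-[2,4,6-trihydroxy-3-(3-methylbut-2-en-1-yl)phenyl]propan-1-one | CC(C)=CCc1cc(CCC(=O)c2c(O)cc(O)c(CC=C(C)C)c2O)cc(O)c1O | target

**Step count and risks**

Total step count: 9. Longest linear sequence: 8 steps (steps 1–5, then 7, 8 and 9); step 6 is the only step of the second branch.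

The three steps most likely to fail:

1. Step 8. The ring closure may take the aldol course instead of the Claisen course, or methoxide may cleave the 2-substituted 1,3-diketone (retro-Claisen) before it cyclises. Fallback, setting out from 8 and coming back at 17, with ring A brought in as a preformed nucleophile: phloroglucinol F1 would be converted with NaH and MOMCl in DMF into 1,3,5-tris(methoxymethoxy)benzene F2. Ortho-lithiation (n-BuLi, THF, 0 °C) and allylation with 10 in the presence of CuBr·SMe2 (10 mol%) would give 1,3,5-tris(methoxymethoxy)-2-(3-methylbut-2-en-1-yl)benzene F3. A second ortho-lithiation (n-BuLi, TMEDA, THF, 0 °C) at either of the two equivalent ring positions would give [2,4,6-tris(methoxymethoxy)-3-(3-methylbut-2-en-1-yl)phenyl]lithium F4. Its addition to Weinreb amide 8 (−78 → 0 °C) would give 3-[3,4-bis(methoxymethoxy)-5-(3-methylbut-2-en-1-yl)phenyl]-1-[2,4,6-tris(methoxymethoxy)-3-(3-methylbut-2-en-1-yl)phenyl]propan-1-one F5, and acidic methanolysis under the conditions of step 9 would then give 17.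

2. Step 7. Incomplete formation of the trianion, proton transfer between it and the amide, or premature cyclisation of the triketo ester on work-up may erode the chain assembly. Fallback, setting out from 8 and coming back at 14, with the chain built ketone first and ester carbon last: acetylacetone F6 would be C-alkylated with 10 (K2CO3, acetone) to 3-(3-methylbut-2-en-1-yl)pentane-2,4-dione F7. Its dianion (LiN(i-Pr)2, 2.1 equiv, THF) would be acylated with 8 at a terminal methyl group to give 8-[3,4-bis(methoxymethoxy)-5-(3-methylbut-2-en-1-yl)phenyl]-3-(3-methylbut-2-en-1-yl)octane-2,4,6-trione F8. The trianion of F8 (LiN(i-Pr)2, 3.1 equiv) would be methoxycarbonylated at the remaining methyl group with dimethyl carbonate to give 14.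

3. Step 1. The phenoxide may attack the less substituted allyl terminus, the tertiary ether may re-ionise and isomerise under palladium, and some alkylation of the 3-OH may occur. Fallback, setting out from 1 and coming back at 3, without pi-allyl chemistry: 1 would be alkylated at the 4-OH with 3-chloro-3-methylbut-1-yne F9 (K2CO3, KI, acetone, 50 °C) to give 3-hydroxy-4-[(2-methylbut-3-yn-2-yl)oxy]benzaldehyde F10. Semi-hydrogenation of the alkyne (H2, Pd/CaCO3 poisoned with Pb(OAc)2, quinoline, EtOAc) would give 3.

**Further compounds**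

F1 | step 8 | phloroglucinol | Oc1cc(O)cc(O)c1
F2 | step 8 | 1,3,5-tris(methoxymethoxy)benzene | COCOc1cc(OCOC)cc(OCOC)c1
F3 | step 8 | 1,3,5-tris(methoxymethoxy)-2-(3-methylbut-2-en-1-yl)benzene | COCOc1cc(OCOC)c(CC=C(C)C)c(OCOC)c1
F4 | step 8 | [2,4,6-tris(methoxymethoxy)-3-(3-methylbut-2-en-1-yl)phenyl]lithium | [Li]c1c(OCOC)cc(OCOC)c(CC=C(C)C)c1OCOC
F5 | step 8 | 3-[3,4-bis(methoxymethoxy)-5-(3-methylbut-2-en-1-yl)phenyl]-1-[2,4,6-tris(methoxymethoxy)-3-(3-methylbut-2-en-1-yl)phenyl]propan-1-one | CC(C)=CCc1cc(CCC(=O)c2c(OCOC)cc(OCOC)c(CC=C(C)C)c2OCOC)cc(OCOC)c1OCOC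
F6 | step 7 | acetylacetone (pentane-2,4-dione) | CC(=O)CC(C)=O
F7 | step 7 | 3-(3-methylbut-2-en-1-yl)pentane-2,4-dione | CC(=O)C(CC=C(C)C)C(C)=O
F8 | step 7 | 8-[3,4-bis(methoxymethoxy)-5-(3-methylbut-2-en-1-yl)phenyl]-3-(3-methylbut-2-en-1-yl)octane-2,4,6-trione | CC(=O)C(CC=C(C)C)C(=O)CC(=O)CCc1cc(CC=C(C)C)c(OCOC)c(OCOC)c1
F9 | step 1 | 3-chloro-3-methylbut-1-yne | CC(C)(Cl)C#C
F10 | step 1 | 3-hydroxy-4-[(2-methylbut-3-yn-2-yl)oxy]benzaldehyde | O=Cc1ccc(OC(C)(C)C#C)c(O)c1
A1 | direct plan | 2-[3,4-bis(methoxymethoxy)-5-(3-methylbut-2-en-1-yl)phenyl]-4,4,5,5-tetramethyl-1,3,2-dioxaborolane | CC(C)=CCc1cc(B2OC(C)(C)C(C)(C)O2)cc(OCOC)c1OCOC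
A2 | direct plan | 1-[2,4,6-tris(methoxymethoxy)-3-(3-methylbut-2-en-1-yl)phenyl]prop-2-en-1-one | C=CC(=O)c1c(OCOC)cc(OCOC)c(CC=C(C)C)c1OCOC
A3 | direct plan | 1-[2,4,6-trihydroxy-3-(3-methylbut-2-en-1-yl)phenyl]ethan-1-one | CC(=O)c1c(O)cc(O)c(CC=C(C)C)c1O
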